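(All runs stem from a simulated flask on assumed constants, noise included.)

Slowness was my first suspicion, since a flask that makes product too slowly stands short of its plateau when its time ends.

common to all: gas phase 86 mM (held); catalyst 0.52 mM

| charge | substrate | remark | time |
|---|---|---|---|
| ochre | 0.024 M | run made earlier |  |
| amber | 0.81 M | run made earlier |  |
| larch | 0.040 M |  | 2.0 h |
| alder | 0.12 M |  | 2.0 h |
| ash | 0.40 M |  | 2.0 h |
| elm | 1.2 M |  | 2.0 h |

| run | time / min | product / % | substrate / % |
|---|---|---|---|
| ochre | 10.0 | 45.3 | 55.1 |
| ochre | 20.0 | 63.2 | 36.8 |
| ochre | 30.0 | 66.7 | 33.3 |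
| ochre | 40.0 | 66.9 | 32.8 |
| ochre | 50.0 | 67.7 | 32.7 |
| ochre | 60.0 | 67.1 | 32.6 |
| amber | 5.00 | 7.0 | 93.3 |
| amber | 8.00 | 12.0 | 88.5 |
| amber | 12.0 | 18.1 | 82.7 |
| amber | 20.0 | 27.9 | 72.4 |
| amber | 40.0 | 48.1 | 52.1 |
| amber | 60.0 | 58.8 | 41.0 |

(readings scatter by 0.3 percentage points)

- in percentages every species weighs as the substrate in it: one homo dimer counts as two
- at the start none of the gas is dissolved
- what may be going on: gas phase <-> dissolved gas; substrate + dissolved gas + catalyst <-> catalyst + product; 2 substrate -> homo dimer
- "hardly changes" means that all values lie within two and a half points (for a concentration: within two and a half percent of the largest)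

* [product] at the end for larch, alder, ash, elm, in this order
* the course of these numbers from the first flask to the last (hardly changes / rises, then falls / rises all the way / falls all the way / falls, then rises)

Ochre stopped rising near 67.1% product, so I took that share as the plateau of each flask with the gas held. Amber made product at 0.0122 M/min over its first 12.0 min. From these I built the filling number, amber's rate times the time given, divided by the c(product) the plateau holds: 1.82 for elm, 5.46 for ash, 18.2 for alder and 54.6 for larch. It counts how many times over amber's rate fills the plateau in the time given.

One number was not quite enough. Amber at 60.0 min had a filling number of 1.35, yet stood at 58.8%, which is 87.6% of the plateau read in ochre, so a number just above one did not bring amber to that plateau. Ochre at 10.0 min had a number of 7.59, yet stood at 45.3%, which is 67.5% of its plateau, so a large number on amber's rate did not show that ochre had arrived. Ochre's early rate, 0.00109 M/min, was also lower than amber's, but with it larch still scored 4.86. I therefore committed to plateau values for the three smaller flasks: 0.0268 M, 0.0805 M and 0.268 M. Elm's number exceeds amber's, so I put elm between 0.706 M and 0.805 M.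

The forecast gave 0.0269 M, 0.0806 M, 0.268 M and 0.77 M, course rises all the way, holding that “This equilibrium fraction should apply to every flask”. Its elm value lies inside my range.

The flasks gave 0.0270 M, 0.0809 M, 0.269 M and 0.779 M, course rises all the way.

    gas phase ⇌ dissolved gas, rate k1*(csat - [dissolved gas]) (kL = 0.00296 /s)
    substrate + dissolved gas + catalyst ⇌ catalyst + product (K = 24.1 /M, k = 65.4 /M²/s)
    2 substrate → homo dimer (k = 1.14 × 10⁻⁶ /M/s)

Elm, with a filling number of 1.82, ended with 64.9% product. Ash, reckoned at 1.00 h, had a number of 2.73 and already held 65.8%. Elm stopped far short of its charge because product is undone into substrate and dissolved gas: with that undoing taken away, elm ended at 1.19 M instead of 0.779 M.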